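**Retrosynthetic overview**

1. The target acid is taken back, by ester hydrolysis and desilylation, to the C3-silyl ether of the chroman methyl ester.
2. Structural feature: ring B (O1–C2–C3–C4–C4a–C8a) meets benzoate ring A at the adjacent carbons C4a (bearing C4H2) and C8a (bearing O1, para to the C6 carboxyl). These are an ortho C–H and the ipso carbon of a 4-iodobenzoate.
3. Both arene bonds of ring B, C4–C4a and C8a–O1, are therefore cut together. This gives methyl 4-iodobenzoate and an acyclic C15 fragment with a primary iodide (future C4), a silylated secondary oxygen (future C3–O) and a free tertiary hydroxyl (future O1 on C2), both stereocentres already in place.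
4. The C15 iodide is traced through the 1,2,3-triol to (2Z,6E)-farnesol. Asymmetric epoxidation fixes the future C3, and backside hydrolysis at the tertiary carbon fixes the future C2.
5. Ring order: ring A is bought; ring B is the only ring formed, in the key step.

Key step: step 6

Assumption: (2Z,6E)-farnesol is taken as purchasable in isomerically pure form, and the bridgehead-methyl norbornene of step 6 is treated as a separately prepared mediator that contributes no atoms.

**Step 1**
Reactants: 1 (2Z,6E)-farnesol [(2Z,6E)-3,7,11-trimethyldodeca-2,6,10-trien-1-ol]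
Product: 2 [(2S,3R)-3-[(3E)-4,8-dimethylnona-3,7-dien-1-yl]-3-methyloxiran-2-yl]methanol
Conditions: Ti(OiPr)4 (10 mol%), L-(+)-DET (12 mol%), TBHP (isooctane), 4 Å MS, CH2Cl2, −20 °C
Reagents that add atoms: tert-butyl hydroperoxide, CC(C)(C)OO
Why: Sharpless asymmetric epoxidation; the titanium tartrate complex binds the allylic hydroxyl, so only the 2,3-olefin reacts, and L-(+)-DET should deliver oxygen to the face that gives the (2S,3R)-epoxide of this Z-3,3-disubstituted allylic alcohol, as for nerol-type substrates.

**Step 2**
Reactants: 2 [(2S,3R)-3-[(3E)-4,8-dimethylnona-3,7-dien-1-yl]-3-methyloxiran-2-yl]methanol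
Product: 3 (2S,3S,6E)-3,7,11-trimethyldodeca-6,10-diene-1,2,3-triol
Conditions: HClO4 (cat., aq.), THF/H2O, 0 °C to rt
Reagents that add atoms: water, O
Why: Acid-catalysed epoxide hydrolysis with borderline SN2 character; water should attack the protonated epoxide at the tertiary carbon from the backside, so C3 is inverted to S while C2 keeps its C–O bond and stays S, and the distal trisubstituted olefins cannot trap the developing cation in a favourable ring size.

**Step 3**
Reactants: 3 (2S,3S,6E)-3,7,11-trimethyldodeca-6,10-diene-1,2,3-triol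
Product: 4 (2S,3S,6E)-2,3-dihydroxy-3,7,11-trimethyldodeca-6,10-dien-1-yl 4-methylbenzenesulfonate
Conditions: TsCl (1.05 equiv), Et3N, Bu2SnO (2 mol%), CH2Cl2, 0 °C to rt
Reagents that add atoms: 4-toluenesulfonyl chloride, Cc1ccc(cc1)S(Cl)(=O)=O
Why: Stannylene-acetal-catalysed regioselective sulfonylation of a 1,2-diol, which activates the primary oxygen and leaves the secondary and tertiary hydroxyls free.

**Step 4**
Reactants: 4 (2S,3S,6E)-2,3-dihydroxy-3,7,11-trimethyldodeca-6,10-dien-1-yl 4-methylbenzenesulfonate
Product: 5 (2S,3S,6E)-2-(tert-butyldimethylsilyloxy)-3-hydroxy-3,7,11-trimethyldodeca-6,10-dien-1-yl 4-methylbenzenesulfonate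
Conditions: TBSOTf (1.1 equiv), 2,6-lutidine, CH2Cl2, −78 °C
Reagents that add atoms: tert-butyldimethylsilyl trifluoromethanesulfonate, CC(C)(C)[Si](C)(C)OS(=O)(=O)C(F)(F)F
Why: Silyl ether formation under non-nucleophilic base; at low temperature with one equivalent the secondary hydroxyl should be silylated far faster than the tertiary one, and the conditions cannot close the hydroxy tosylate to an epoxide.

**Step 5**
Reactants: 5 (2S,3S,6E)-2-(tert-butyldimethylsilyloxy)-3-hydroxy-3,7,11-trimethyldodeca-6,10-dien-1-yl 4-methylbenzenesulfonate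
Product: 6 (2R,3S,6E)-2-(tert-butyldimethylsilyloxy)-1-iodo-3,7,11-trimethyldodeca-6,10-dien-3-ol
Conditions: NaI (5 equiv), acetone, reflux, dark
Reagents that add atoms: sodium iodide, [Na+].[I-]
Why: Finkelstein SN2 displacement at the primary carbon, driven by precipitation of the sodium sulfonate; no stereocentre is touched, and the descriptor at C2 changes from S to R only because CH2I outranks C3.

**Step 6**
Reactants: 6 (2R,3S,6E)-2-(tert-butyldimethylsilyloxy)-1-iodo-3,7,11-trimethyldodeca-6,10-dien-3-ol; 7 methyl 4-iodobenzoate (1.5 equiv)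
Product: 9 methyl (2S,3S)-3-(tert-butyldimethylsilyloxy)-2-[(3E)-4,8-dimethylnona-3,7-dien-1-yl]-2-methyl-3,4-dihydro-2H-chromene-6-carboxylate, via ortho-alkylated arylpalladium iodide 8 (not isolated)
Conditions: Pd(OAc)2 (10 mol%), XPhos (20 mol%), 1-methylbicyclo[2.2.1]hept-2-ene (1.0 equiv), Cs2CO3 (3 equiv), 1,4-dioxane, 100 °C
Reagents that add atoms: none
Why: Proposed new method: zerovalent palladium formed from Pd(OAc)2 and XPhos inserts into the C–I bond of 7, exo-carbopalladation of the norbornene and carbonate-assisted ortho C–H palladation give the five-membered aryl–norbornyl palladacycle, and this takes up the primary C–I bond of 6 by SN2-type oxidative addition to tetravalent palladium and forms C4–C4a by reductive elimination. The bridgehead methyl group of the norbornene should then force beta-carbon elimination after this single alkylation, releasing the norbornene and leaving arylpalladium iodide 8, whose tertiary hydroxyl is deprotonated by Cs2CO3 and bound to divalent palladium. Ring B is closed by C(aryl)–O reductive elimination from the resulting seven-membered oxapalladacycle, an ipso substitution at C8a that gives the six-membered cyclic ether and is favoured by the para ester and the bulky biarylphosphine. The closest known reaction type is the Catellani-type palladium/norbornene annulation in which ortho alkylation is ended by intramolecular ipso C–N or C–O coupling (indolines and tetrahydroquinolines from haloalkylamines or aziridines, 2,3-dihydrobenzofurans from epoxides); new here are closure of a six-membered ether by a tertiary alkoxide, an ortho-unsubstituted aryl iodide and a beta-branched, beta-silyloxy primary iodide. No stereocentre is created, because only the C1–I and O–H bonds of 6 react and the tertiary C–O bond is never broken, so C2 and C3 of the chroman are carried over unchanged. The step needs mono- over double ortho alkylation (secured by the bridgehead-substituted norbornene), ipso etherification over Heck-type termination (secured by the tethered alkoxide, which has no hydrogen on its carbinol carbon, and by the absence of any olefin more reactive than trisubstituted) and six- over five-membered closure (secured by the silyl group on the secondary oxygen).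

**Step 7**
Reactants: 9 methyl (2S,3S)-3-(tert-butyldimethylsilyloxy)-2-[(3E)-4,8-dimethylnona-3,7-dien-1-yl]-2-methyl-3,4-dihydro-2H-chromene-6-carboxylate
Product: 10 methyl (2S,3S)-2-[(3E)-4,8-dimethylnona-3,7-dien-1-yl]-3-hydroxy-2-methyl-3,4-dihydro-2H-chromene-6-carboxylate
Conditions: Bu4NF, THF, 0 °C to rt
Reagents that add atoms: none
Why: Fluoride-mediated desilylation driven by the strong Si–F bond; the methyl ester, the aryl ether and the olefins are inert to it, and chromatography at this stage removes the ammonium salts before the acid is made.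

**Step 8**
Reactants: 10 methyl (2S,3S)-2-[(3E)-4,8-dimethylnona-3,7-dien-1-yl]-3-hydroxy-2-methyl-3,4-dihydro-2H-chromene-6-carboxylate
Product: 12 (2S,3S)-2-[(3E)-4,8-dimethylnona-3,7-dien-1-yl]-3-hydroxy-2-methyl-3,4-dihydro-2H-chromene-6-carboxylic acid, via lithium carboxylate 11 (not isolated)
Conditions: LiOH·H2O, THF/MeOH/H2O, rt; then 1 M HCl to pH 3, 0 °C
Reagents that add atoms: lithium hydroxide, [Li+].[OH-]
Why: Ester saponification by acyl–oxygen cleavage followed by cold, brief acidification; neither stereocentre is epimerisable and the trisubstituted olefins should tolerate the short contact with dilute acid.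

**Compound list**

1 | (2Z,6E)-farnesol, (2Z,6E)-3,7,11-trimethyldodeca-2,6,10-trien-1-ol | CC(C)=CCC/C(C)=C/CC/C(C)=C\CO | starting material
2 | [(2S,3R)-3-[(3E)-4,8-dimethylnona-3,7-dien-1-yl]-3-methyloxiran-2-yl]methanol | CC(C)=CCC/C(C)=C/CC[C@@]1(C)O[C@H]1CO | intermediate
3 | (2S,3S,6E)-3,7,11-trimethyldodeca-6,10-diene-1,2,3-triol | CC(C)=CCC/C(C)=C/CC[C@](C)(O)[C@H](CO)O | intermediate
4 | (2S,3S,6E)-2,3-dihydroxy-3,7,11-trimethyldodeca-6,10-dien-1-yl 4-methylbenzenesulfonate | CC(C)=CCC/C(C)=C/CC[C@](C)(O)[C@H](COS(=O)(=O)c1ccc(C)cc1)O | intermediate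
5 | (2S,3S,6E)-2-(tert-butyldimethylsilyloxy)-3-hydroxy-3,7,11-trimethyldodeca-6,10-dien-1-yl 4-methylbenzenesulfonate | CC(C)=CCC/C(C)=C/CC[C@](C)(O)[C@H](COS(=O)(=O)c1ccc(C)cc1)O[Si](C)(C)C(C)(C)C | intermediate
6 | (2R,3S,6E)-2-(tert-butyldimethylsilyloxy)-1-iodo-3,7,11-trimethyldodeca-6,10-dien-3-ol | CC(C)=CCC/C(C)=C/CC[C@](C)(O)[C@H](CI)O[Si](C)(C)C(C)(C)C | intermediate
7 | methyl 4-iodobenzoate | COC(=O)c1ccc(I)cc1 | starting material
8 | iodo{2-[(2S,3S,6E)-2-(tert-butyldimethylsilyloxy)-3-hydroxy-3,7,11-trimethyldodeca-6,10-dien-1-yl]-4-(methoxycarbonyl)phenyl}palladium, an arylpalladium iodide of divalent palladium (phosphine ligand omitted) | CC(C)=CCC/C(C)=C/CC[C@](C)(O)[C@H](Cc1cc(C(=O)OC)ccc1[Pd]I)O[Si](C)(C)C(C)(C)C | intermediate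
9 | methyl (2S,3S)-3-(tert-butyldimethylsilyloxy)-2-[(3E)-4,8-dimethylnona-3,7-dien-1-yl]-2-methyl-3,4-dihydro-2H-chromene-6-carboxylate | CC(C)=CCC/C(C)=C/CC[C@]1(C)Oc2ccc(C(=O)OC)cc2C[C@@H]1O[Si](C)(C)C(C)(C)C | intermediate
10 | methyl (2S,3S)-2-[(3E)-4,8-dimethylnona-3,7-dien-1-yl]-3-hydroxy-2-methyl-3,4-dihydro-2H-chromene-6-carboxylate | CC(C)=CCC/C(C)=C/CC[C@]1(C)Oc2ccc(C(=O)OC)cc2C[C@@H]1O | intermediate
11 | lithium (2S,3S)-2-[(3E)-4,8-dimethylnona-3,7-dien-1-yl]-3-hydroxy-2-methyl-3,4-dihydro-2H-chromene-6-carboxylate | CC(C)=CCC/C(C)=C/CC[C@]1(C)Oc2ccc(C(=O)[O-])cc2C[C@@H]1O.[Li+] | intermediate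
12 | (2S,3S)-2-[(3E)-4,8-dimethylnona-3,7-dien-1-yl]-3-hydroxy-2-methyl-3,4-dihydro-2H-chromene-6-carboxylic acid (CNP0189862.2) | CC(C)=CCC/C(C)=C/CC[C@]1(C)Oc2ccc(C(=O)O)cc2C[C@@H]1O | target

**Step count**

Total steps: 8. Longest linear sequence: 8 steps (from 1 to 12); 7 enters at step 6.

**Steps most likely to fail**

Step 6. The SN2-type oxidative addition of the beta-branched, beta-silyloxy iodide to the palladacycle may be too slow. Then norbornene-free ipso pathways, a second ortho alkylation, base-induced intramolecular displacement of iodide by the tertiary alkoxide, or 1,2-silyl migration followed by five-membered closure could take over. The fallback uses known chemistry, sets out from 6 and comes back at 9, and makes the two arene bonds in separate operations. Iodide 6 would be joined to commercial methyl 4-chloro-3-iodobenzoate by nickel-catalysed reductive cross-electrophile coupling (NiI2, 4,4'-di-tert-butyl-2,2'-bipyridine, Zn dust, DMA, 60 °C). This should link the primary alkyl carbon to the aryl carbon that carried iodine and leave the aryl chloride, the free tertiary alcohol, the silyl ether and the ester alone, giving methyl 3-[(2S,3S,6E)-2-(tert-butyldimethylsilyloxy)-3-hydroxy-3,7,11-trimethyldodeca-6,10-dien-1-yl]-4-chlorobenzoate F1. Intramolecular Buchwald–Hartwig-type etherification of the tertiary alcohol onto the ester-activated aryl chloride (Pd(OAc)2, 2-(di-tert-butylphosphino)-1,1'-binaphthyl, Cs2CO3, toluene, 80 °C) would then close ring B and return to 9.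

Step 2. Partial ionisation of the protonated epoxide to a free tertiary cation, or competing attack of water at C2, would erode diastereomeric and enantiomeric purity. The fallback sets out from 1 and comes back at 3, and moves the inversion from the tertiary to the secondary carbon. Epoxidation of 1 with the enantiomeric tartrate (Ti(OiPr)4, D-(−)-DET, TBHP, 4 Å MS, CH2Cl2, −20 °C) would give [(2R,3S)-3-[(3E)-4,8-dimethylnona-3,7-dien-1-yl]-3-methyloxiran-2-yl]methanol F2. In aqueous NaOH/tert-butanol at 70 °C, Payne rearrangement would invert C2 and give, in equilibrium, (2S,5E)-6,10-dimethyl-2-[(2S)-oxiran-2-yl]undeca-5,9-dien-2-ol F3. Hydroxide would open its terminal epoxide carbon to give 3 with the tertiary centre never involved.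

Step 5. Substitution at the beta-branched, beta-silyloxy primary carbon may be slow, so that prolonged heating leads to elimination or loss of the silyl group. The fallback sets out from 3 and comes back at 6, and installs iodine before the silyl group by phosphonium activation instead of sulfonate displacement. Triol 3 would be treated with PPh3, I2 and imidazole (THF/MeCN, 0 °C; Appel-type iodination, selective for the primary hydroxyl) to give (2R,3S,6E)-1-iodo-3,7,11-trimethyldodeca-6,10-diene-2,3-diol F4. Selective silylation of its secondary hydroxyl (TBSOTf, 2,6-lutidine, CH2Cl2, −78 °C) would give 6.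

**Further compounds**

F1 | step 6 | methyl 3-[(2S,3S,6E)-2-(tert-butyldimethylsilyloxy)-3-hydroxy-3,7,11-trimethyldodeca-6,10-dien-1-yl]-4-chlorobenzoate | CC(C)=CCC/C(C)=C/CC[C@](C)(O)[C@H](Cc1cc(C(=O)OC)ccc1Cl)O[Si](C)(C)C(C)(C)C
F2 | step 2 | [(2R,3S)-3-[(3E)-4,8-dimethylnona-3,7-dien-1-yl]-3-methyloxiran-2-yl]methanol | CC(C)=CCC/C(C)=C/CC[C@]1(C)O[C@@H]1CO
F3 | step 2 | (2S,5E)-6,10-dimethyl-2-[(2S)-oxiran-2-yl]undeca-5,9-dien-2-ol | CC(C)=CCC/C(C)=C/CC[C@](C)(O)[C@@H]1CO1
F4 | step 5 | (2R,3S,6E)-1-iodo-3,7,11-trimethyldodeca-6,10-diene-2,3-diol | CC(C)=CCC/C(C)=C/CC[C@](C)(O)[C@H](CI)O
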